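**Retrosynthetic overview**

1. Numbering: the methylidene decalin is rings A (C1–C5, C10; C4 = CMe2) and B (C5–C10; C8 carries =CH2, C9 carries the C11–C11' link); the other decalin is rings C (C5'–C10'; C8'=C9') and D (C1'–C5', C10').
2. C8=CH2 comes from a C8 ketone (Wittig). Ring A is opened at C3–C4: the gem-dimethyl quaternary carbon C4, bonded to ring-fusion carbon C5 and to CH2 group C3, is a C5 isopropenyl group lacking one C–C bond, so hydrogen atom transfer (MHAT) to the isopropenyl group and nickel-mediated coupling with a C3 iodide on the C10 propyl arm close ring A last.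
3. The seco-A ring B (C5 isopropenyl, quaternary C10, C8 ketone, C9 side chain) comes from cleavage of the cyclobutane C–C bond of a (+)-verbenone adduct: verbenone's CMe2 bridge is C4, its bridgehead is C5, cuprate addition anti to the bridge sets C10, and the only enolisable α-carbon is C9.
4. C9–C11 comes from enolate alkylation with the C16 iodide of the cis-fused C/D decalin, made from (S)-carvone (ring C) by the same hydroalkylation run intermolecularly, intramolecular enolate alkylation (ring D, cis), then Shapiro reaction and ethylene oxide.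
5. Ring order: C (carvone) and B (six-membered ring of verbenone) from the chiral pool, D in step 4, A last in step 13.

Key step: step 13

Assumption (stereochemical reading): the SMILES is taken as written, that is a trans-fused methylidene decalin (C5 S, C9 S, C10 S) linked to a cis-fused decalin (C5' R, C10' S); both are built deliberately.
Assumption (supply): (1R,5R)-(+)-verbenone is bought; it is also the one-step allylic oxidation product of (+)-α-pinene.
Remark: metal enolates formed by deprotonation or conjugate addition are treated as reactive forms of the numbered ketones and carry no numbers of their own.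

**Route**

Step 1
Reactants: 1 (S)-(+)-carvone
Product: 2 (5S,6R)-2,6-dimethyl-5-(prop-1-en-2-yl)cyclohex-2-en-1-one (trans-6-methylcarvone)
Conditions: LiN(i-Pr)2, THF, −78 °C; MeI, −78 → 0 °C
Reagents that add atoms: iodomethane, IC
Why: Kinetic α'-enolate alkylation of the cross-conjugated enone puts the methyl group on the future C10', anti to the isopropenyl group; this centre is re-enolised in step 4, so its configuration is not critical.

Step 2
Reactants: 2 (5S,6R)-2,6-dimethyl-5-(prop-1-en-2-yl)cyclohex-2-en-1-one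
Product: 3 (2R,3S,6S)-2,6-dimethyl-3-(prop-1-en-2-yl)cyclohexan-1-one
Conditions: LiBH(s-Bu)3, THF, −78 °C; then H2O
Reagents that add atoms: none
Why: Conjugate hydride reduction of the β-monosubstituted enone by a bulky trialkylborohydride removes the enone, which would compete for the metal hydride in step 3; the new methyl-bearing centre (C8') becomes sp2 again in step 6, so either epimer serves.

Step 3
Reactants: 3 (2R,3S,6S)-2,6-dimethyl-3-(prop-1-en-2-yl)cyclohexan-1-one
Product: 4 (2R,3S,6S)-3-(5-chloro-2-methylpentan-2-yl)-2,6-dimethylcyclohexan-1-one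
Conditions: 1-chloro-3-iodopropane, Mn(dpm)3 (cat., dpm = dipivaloylmethanate), Ni(acac)2 (cat.), PhSiH3, K2CO3, (CF3)2CHOH/ClCH2CH2Cl, rt
Reagents that add atoms: 1-chloro-3-iodopropane, ClCCCI
Why: Mn/Ni dual-catalytic Markovnikov hydroalkylation (hydrogen atom transfer to the isopropenyl CH2, capture of the tertiary radical by the alkylnickel species from the C–I bond) should build the gem-dimethyl quaternary carbon C4' and leave the C–Cl bond for step 4; no stereocentre is formed.

Step 4
Reactants: 4 (2R,3S,6S)-3-(5-chloro-2-methylpentan-2-yl)-2,6-dimethylcyclohexan-1-one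
Product: 5 (2S,4aR,8aS)-2,5,5,8a-tetramethyloctahydronaphthalen-1(2H)-one (cis-fused; the C2 epimer serves equally)
Conditions: KOtBu, NaI (cat.), t-BuOH/THF, 50 °C
Reagents that add atoms: none
Why: Intramolecular enolate C-alkylation (6-exo-tet) under equilibrating conditions closes ring D at the methyl-bearing α-carbon next to the tether; attack perpendicular to the enolate plane from an arm held on the neighbouring carbon C5' can only give the cis ring fusion, which sets C10' relative to C5', and the other enolate has no electrophile within reach.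

Step 5
Reactants: 5 (2S,4aR,8aS)-2,5,5,8a-tetramethyloctahydronaphthalen-1(2H)-one
Product: 6 N'-[(1E,2S,4aR,8aS)-2,5,5,8a-tetramethyloctahydronaphthalen-1(2H)-ylidene]-2,4,6-tri(propan-2-yl)benzenesulfonohydrazide
Conditions: 2,4,6-(i-Pr)3C6H2SO2NHNH2, HCl (cat.), THF, rt
Reagents that add atoms: 2,4,6-triisopropylbenzenesulfonohydrazide, CC(C)c1cc(C(C)C)c(c(c1)C(C)C)S(=O)(=O)NN
Why: Acid-catalysed condensation to the arylsulfonylhydrazone (first half of the Shapiro reaction) is known for 2,2,6-trisubstituted cyclohexanones; the N–N bond should lie anti to the quaternary carbon.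

Step 6
Reactants: 6 the arylsulfonylhydrazone of 5
Product: 8 2-[(4aR,8aS)-2,5,5,8a-tetramethyl-3,4,4a,5,6,7,8,8a-octahydronaphthalen-1-yl]ethan-1-ol, via vinyllithium 7 (not isolated)
Conditions: n-BuLi (2.2 equiv), THF, −78 → 0 °C; ethylene oxide, −78 °C → rt; then H2O
Reagents that add atoms: ethylene oxide, C1CO1
Why: Shapiro reaction: the only α-hydrogen is at C8', so double deprotonation and loss of sulfinate and N2 give the tetrasubstituted vinyllithium regiospecifically, which opens ethylene oxide to the homoallylic alcohol.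

Step 7
Reactants: 8 2-[(4aR,8aS)-2,5,5,8a-tetramethyl-3,4,4a,5,6,7,8,8a-octahydronaphthalen-1-yl]ethan-1-ol
Product: 9 (4aR,8aS)-1-(2-iodoethyl)-2,5,5,8a-tetramethyl-3,4,4a,5,6,7,8,8a-octahydronaphthalene
Conditions: I2, PPh3, imidazole, CH2Cl2, 0 °C → rt
Reagents that add atoms: iodine, [I][I]
Why: Appel-type iodination of the primary alcohol by SN2 displacement of the alkoxyphosphonium ion; the neutral conditions leave the tetrasubstituted alkene untouched.

Step 8
Reactants: 10 (1R,5R)-(+)-verbenone
Product: 11 (1R,4R,5R)-4-[3-(tert-butyldimethylsilyloxy)propyl]-4,6,6-trimethylbicyclo[3.1.1]heptan-2-one (propyl arm anti to the gem-dimethyl bridge)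
Conditions: TBSO(CH2)3MgBr, CuBr·SMe2 (cat.), THF, −40 → 0 °C; then H2O
Reagents that add atoms: 3-(tert-butyldimethylsilyloxy)propylmagnesium bromide, CC(C)(C)[Si](C)(C)OCCC[Mg]Br
Why: Copper-catalysed conjugate addition of the Grignard reagent to verbenone occurs on the face anti to the gem-dimethyl bridge, which places the three-carbon arm on C10 trans to the future C4 and so fixes the quaternary stereocentre C10.

Step 9
Reactants: 11 the verbenone adduct and 9 the C16 iodide
Product: 12 (1R,3S,4S,5S)-4-[3-(tert-butyldimethylsilyloxy)propyl]-4,6,6-trimethyl-3-{2-[(4aR,8aS)-2,5,5,8a-tetramethyl-3,4,4a,5,6,7,8,8a-octahydronaphthalen-1-yl]ethyl}bicyclo[3.1.1]heptan-2-one (new side chain anti to the bridge)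
Conditions: LiN(i-Pr)2, THF, −78 °C; 9, HMPA, −78 °C → rt
Reagents that add atoms: none
Why: Enolate alkylation (SN2) unites the two halves at C9–C11; the bridgehead α-carbon cannot enolise, so deprotonation is regiospecific at C9, and the C9 configuration (expected anti to the bridge, the wrong one) is corrected by equilibration in step 11.

Step 10
Reactants: 12 the coupled bicyclic ketone
Product: 13 (4S,5S,6S)-5-(3-acetoxypropyl)-5-methyl-4-(prop-1-en-2-yl)-6-{2-[(4aR,8aS)-2,5,5,8a-tetramethyl-3,4,4a,5,6,7,8,8a-octahydronaphthalen-1-yl]ethyl}cyclohex-1-en-1-yl acetate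
Conditions: Ac2O, BF3·OEt2 (cat.), Zn(OAc)2 (cat.), 0 °C → rt
Reagents that add atoms: acetic anhydride, CC(=O)OC(C)=O
Why: Lewis-acid-promoted, Grob-type fragmentation of the nopinone-type cyclobutyl ketone in acetic anhydride (carbonyl-assisted heterolysis of the strained C4–C7 bond, loss of a methyl proton from the tertiary cation, trapping as enol acetate) should unveil ring B with the C5 isopropenyl group while C5 and C10 keep their configuration; the same reagent pair is known to exchange a primary silyl ether for an acetate.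

Step 11
Reactants: 13 the enol acetate
Product: 14 (2R,3S,4S)-3-(3-hydroxypropyl)-3-methyl-4-(prop-1-en-2-yl)-2-{2-[(4aR,8aS)-2,5,5,8a-tetramethyl-3,4,4a,5,6,7,8,8a-octahydronaphthalen-1-yl]ethyl}cyclohexan-1-one
Conditions: K2CO3 (cat.), MeOH, rt
Reagents that add atoms: none
Why: Base-catalysed transesterification removes both acetyl groups, and the liberated ketone should epimerise at C9 to the equatorial side chain (cis to the C10 methyl group, as in the target), which is the thermodynamically preferred arrangement.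

Step 12
Reactants: 14 the keto alcohol
Product: 15 (2R,3S,4S)-3-(3-iodopropyl)-3-methyl-4-(prop-1-en-2-yl)-2-{2-[(4aR,8aS)-2,5,5,8a-tetramethyl-3,4,4a,5,6,7,8,8a-octahydronaphthalen-1-yl]ethyl}cyclohexan-1-one
Conditions: I2, PPh3, imidazole, CH2Cl2, 0 °C
Reagents that add atoms: iodine, [I][I]
Why: Appel-type iodination as in step 7; the weakly basic, non-enolising conditions avoid intramolecular C-alkylation of the ketone by the new iodide.

Step 13
Reactants: 15 the keto iodide
Product: 16 (1R,4aS,8aS)-5,5,8a-trimethyl-1-{2-[(4aR,8aS)-2,5,5,8a-tetramethyl-3,4,4a,5,6,7,8,8a-octahydronaphthalen-1-yl]ethyl}octahydronaphthalen-2(1H)-one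
Conditions: Mn(dpm)3 (cat.), Ni(acac)2 (cat.), PhSiH3 (slow addition), K2CO3, (CF3)2CHOH/ClCH2CH2Cl, high dilution, rt
Reagents that add atoms: none
Why: Proposed new method: the manganese hydride generated from Mn(dpm)3 and PhSiH3 transfers a hydrogen atom to the CH2 terminus of the C5 isopropenyl group and so creates the tertiary C4 radical that already carries both methyl groups, while low-valent nickel takes up the primary C3–I bond; capture of the C4 radical at the alkylnickel centre and reductive elimination forge the C3–C4 bond. The closest known reaction type is the intermolecular Mn/Ni dual-catalytic Markovnikov hydroalkylation of 1,1-disubstituted alkenes with unactivated primary alkyl iodides to quaternary carbons (the reaction of step 3), here run between two ends of one molecule. Ring A (C1, C2, C3, C4, C5, C10) closes in a formal 6-exo-tet sense at C3, through a seven-membered nickelacycle, as a chair fused to the ring B chair. No stereocentre is formed, since C4 becomes the gem-dimethyl carbon; the trans ring fusion follows from C5 and C10, fixed in steps 8 and 10, whose two arms are trans and diequatorial and can only bridge to a trans-decalin. The step needs chemoselective hydrogen atom transfer to the 1,1-disubstituted alkene in the presence of the tetrasubstituted C8'=C9' alkene and the C8 ketone, which the much slower transfer to a tetrasubstituted alkene flanked by quaternary C10' should secure, and it needs ring closure to outrun reduction of either terminus, which the gem-disubstituted C10 in the tether, high dilution and slow addition of the silane favour.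

Step 14
Reactants: 16 the tetracyclic ketone
Product: 17 the target, (4aS,5S,8aS)-1,1,4a-trimethyl-6-methylidene-5-{2-[(4aR,8aS)-2,5,5,8a-tetramethyl-3,4,4a,5,6,7,8,8a-octahydronaphthalen-1-yl]ethyl}decahydronaphthalene
Conditions: Ph3PCH3Br, KOtBu, toluene, 80 °C
Reagents that add atoms: methyltriphenylphosphonium bromide, C[P+](c1ccccc1)(c1ccccc1)c1ccccc1.[Br-]
Why: Wittig methylenation of the hindered C8 ketone is well precedented for 8-oxo decalones of the labdane type; C9 is already in its thermodynamic configuration, so the basic conditions should not erode it.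

**Compound list**

1 | (S)-(+)-carvone, (5S)-2-methyl-5-(prop-1-en-2-yl)cyclohex-2-en-1-one | CC1=CC[C@@H](CC1=O)C(C)=C | starting material
2 | (5S,6R)-2,6-dimethyl-5-(prop-1-en-2-yl)cyclohex-2-en-1-one | CC1=CC[C@@H]([C@@H](C)C1=O)C(C)=C | intermediate
3 | (2R,3S,6S)-2,6-dimethyl-3-(prop-1-en-2-yl)cyclohexan-1-one | C[C@H]1CC[C@@H]([C@@H](C)C1=O)C(C)=C | intermediate
4 | (2R,3S,6S)-3-(5-chloro-2-methylpentan-2-yl)-2,6-dimethylcyclohexan-1-one | C[C@H]1CC[C@@H]([C@@H](C)C1=O)C(C)(C)CCCCl | intermediate
5 | (2S,4aR,8aS)-2,5,5,8a-tetramethyloctahydronaphthalen-1(2H)-one, cis-fused | O=C1[C@@H](C)CC[C@@H]2C(C)(C)CCC[C@]12C | intermediate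
6 | N'-[(1E,2S,4aR,8aS)-2,5,5,8a-tetramethyloctahydronaphthalen-1(2H)-ylidene]-2,4,6-tri(propan-2-yl)benzenesulfonohydrazide | CC(C)c1cc(C(C)C)c(c(c1)C(C)C)S(=O)(=O)N/N=C1\[C@@H](C)CC[C@@H]2C(C)(C)CCC[C@]12C | intermediate
7 | [(4aR,8aS)-2,5,5,8a-tetramethyl-3,4,4a,5,6,7,8,8a-octahydronaphthalen-1-yl]lithium | [Li]C1=C(C)CC[C@@H]2C(C)(C)CCC[C@]12C | intermediate (not isolated)
8 | 2-[(4aR,8aS)-2,5,5,8a-tetramethyl-3,4,4a,5,6,7,8,8a-octahydronaphthalen-1-yl]ethan-1-ol | OCCC1=C(C)CC[C@@H]2C(C)(C)CCC[C@]12C | intermediate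
9 | (4aR,8aS)-1-(2-iodoethyl)-2,5,5,8a-tetramethyl-3,4,4a,5,6,7,8,8a-octahydronaphthalene | ICCC1=C(C)CC[C@@H]2C(C)(C)CCC[C@]12C | intermediate
10 | (1R,5R)-(+)-verbenone, (1R,5R)-4,6,6-trimethylbicyclo[3.1.1]hept-3-en-2-one | CC1=CC(=O)[C@@H]2C[C@H]1C2(C)C | starting material
11 | (1R,4R,5R)-4-[3-(tert-butyldimethylsilyloxy)propyl]-4,6,6-trimethylbicyclo[3.1.1]heptan-2-one | C[C@@]1(CCCO[Si](C)(C)C(C)(C)C)CC(=O)[C@@H]2C[C@H]1C2(C)C | intermediate
12 | (1R,3S,4S,5S)-4-[3-(tert-butyldimethylsilyloxy)propyl]-4,6,6-trimethyl-3-{2-[(4aR,8aS)-2,5,5,8a-tetramethyl-3,4,4a,5,6,7,8,8a-octahydronaphthalen-1-yl]ethyl}bicyclo[3.1.1]heptan-2-one | C[C@@]1(CCCO[Si](C)(C)C(C)(C)C)[C@H](CCC3=C(C)CC[C@@H]4C(C)(C)CCC[C@]34C)C(=O)[C@@H]2C[C@H]1C2(C)C | intermediate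
13 | (4S,5S,6S)-5-(3-acetoxypropyl)-5-methyl-4-(prop-1-en-2-yl)-6-{2-[(4aR,8aS)-2,5,5,8a-tetramethyl-3,4,4a,5,6,7,8,8a-octahydronaphthalen-1-yl]ethyl}cyclohex-1-en-1-yl acetate | CC(=O)OC1=CC[C@@H](C(C)=C)[C@](C)(CCCOC(C)=O)[C@@H]1CCC3=C(C)CC[C@@H]4C(C)(C)CCC[C@]34C | intermediate
14 | (2R,3S,4S)-3-(3-hydroxypropyl)-3-methyl-4-(prop-1-en-2-yl)-2-{2-[(4aR,8aS)-2,5,5,8a-tetramethyl-3,4,4a,5,6,7,8,8a-octahydronaphthalen-1-yl]ethyl}cyclohexan-1-one | O=C1CC[C@@H](C(C)=C)[C@](C)(CCCO)[C@H]1CCC3=C(C)CC[C@@H]4C(C)(C)CCC[C@]34C | intermediate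
15 | (2R,3S,4S)-3-(3-iodopropyl)-3-methyl-4-(prop-1-en-2-yl)-2-{2-[(4aR,8aS)-2,5,5,8a-tetramethyl-3,4,4a,5,6,7,8,8a-octahydronaphthalen-1-yl]ethyl}cyclohexan-1-one | O=C1CC[C@@H](C(C)=C)[C@](C)(CCCI)[C@H]1CCC3=C(C)CC[C@@H]4C(C)(C)CCC[C@]34C | intermediate
16 | (1R,4aS,8aS)-5,5,8a-trimethyl-1-{2-[(4aR,8aS)-2,5,5,8a-tetramethyl-3,4,4a,5,6,7,8,8a-octahydronaphthalen-1-yl]ethyl}octahydronaphthalen-2(1H)-one | O=C1CC[C@H]2C(C)(C)CCC[C@]2(C)[C@H]1CCC3=C(C)CC[C@@H]4C(C)(C)CCC[C@]34C | intermediate
17 | CNP0151741.1, (4aS,5S,8aS)-1,1,4a-trimethyl-6-methylidene-5-{2-[(4aR,8aS)-2,5,5,8a-tetramethyl-3,4,4a,5,6,7,8,8a-octahydronaphthalen-1-yl]ethyl}decahydronaphthalene | C=C1CC[C@H]2C(C)(C)CCC[C@]2(C)[C@H]1CCC1=C(C)CC[C@@H]2C(C)(C)CCC[C@]12C | target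

**Step count and risks**

Total step count: 14. Longest linear sequence: 13 steps (steps 1–7, then 9–14).

Steps most likely to fail:

1. Step 13 (labelled step). The tertiary C4 radical may be reduced to an isopropyl group, or the C–I bond may be reduced, before the two ends meet on nickel; a freed primary radical could also add to the isopropenyl terminus in a 7-endo sense. The fallback uses known reaction types, sets out from 14 and comes back at 16. Oxidation of the primary alcohol with Dess–Martin periodinane should give the keto aldehyde F1. Condensation with one equivalent of p-toluenesulfonyl hydrazide at rt (the hindered ketone should not react) should give the aldehyde N-tosylhydrazone F2. Fe(acac)3 and PhSiH3 in EtOH then generate the same C4 radical by hydrogen atom transfer, and it adds in a 6-exo-trig sense to the hydrazone carbon C3 (the known MHAT alkene–hydrazone radical cyclisation) to give the cyclised sulfonylhydrazide F3. Warming F3 with NaOAc in MeOH expels sulfinate and N2, as in the MHAT hydromethylation of alkenes with sulfonylhydrazones, and leaves C3 as CH2, which is 16.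

2. Step 9. Slow SN2 attack by the hindered enolate carbon next to quaternary C10 may let E2 elimination of the homoallylic iodide and proton transfer take over. The fallback sets out from 11 and comes back at 12. Condensation with Me2NNH2 (AcOH cat.) should give the N,N-dimethylhydrazone F4. Its lithium aza-enolate (LiN(i-Pr)2, THF), which is more nucleophilic and less basic than the ketone enolate, is alkylated with 9 to give the alkylated hydrazone F5. Hydrolysis with aqueous CuCl2 in THF returns ketone 12.

3. Step 10. The Lewis acid and acylating medium may cause migration or acylation of the tetrasubstituted C8'=C9' alkene, and the tertiary cation may lose the C5 proton instead of a methyl proton. The fallback moves the C–C cleavage in front of the union; it sets out from 10 and comes back at 14. The same Ac2O/BF3·OEt2/Zn(OAc)2 opening applied to verbenone itself should give the dienyl acetate F6, and K2CO3 in MeOH should give the monocyclic enone F7. Copper-catalysed addition of TBSO(CH2)3MgBr with Me3SiCl, anti to the C5 isopropenyl group, should give the regiodefined silyl enol ether F8. MeLi releases the C9 lithium enolate, which is alkylated with 9 (HMPA) and equilibrated with K2CO3 in MeOH to the keto silyl ether F9. n-Bu4NF in THF then gives 14.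

Further compounds
F1 | step 13 | 3-[(1S,2R,6S)-1-methyl-3-oxo-6-(prop-1-en-2-yl)-2-{2-[(4aR,8aS)-2,5,5,8a-tetramethyl-3,4,4a,5,6,7,8,8a-octahydronaphthalen-1-yl]ethyl}cyclohexyl]propanal | O=C1CC[C@@H](C(C)=C)[C@](C)(CCC=O)[C@H]1CCC3=C(C)CC[C@@H]4C(C)(C)CCC[C@]34C
F2 | step 13 | (E)-N-tosylhydrazone of aldehyde F1 | O=C1CC[C@@H](C(C)=C)[C@](C)(CC/C=N/NS(=O)(=O)c2ccc(C)cc2)[C@H]1CCC3=C(C)CC[C@@H]4C(C)(C)CCC[C@]34C
F3 | step 13 | (1R,4aR,6S,8aS)-5,5,8a-trimethyl-6-[2-(4-methylbenzenesulfonyl)hydrazinyl]-1-{2-[(4aR,8aS)-2,5,5,8a-tetramethyl-3,4,4a,5,6,7,8,8a-octahydronaphthalen-1-yl]ethyl}octahydronaphthalen-2(1H)-one (equatorial C3 epimer shown; either serves) | O=C1CC[C@H]2C(C)(C)[C@@H](NNS(=O)(=O)c5ccc(C)cc5)CC[C@]2(C)[C@H]1CCC3=C(C)CC[C@@H]4C(C)(C)CCC[C@]34C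
F4 | step 9 | N,N-dimethylhydrazone of 11 (NMe2 syn to the CH2 group) | C[C@@]1(CCCO[Si](C)(C)C(C)(C)C)C/C(=N\N(C)C)[C@@H]2C[C@H]1C2(C)C
F5 | step 9 | N,N-dimethylhydrazone of 12 (NMe2 anti to the alkylated carbon) | C[C@@]1(CCCO[Si](C)(C)C(C)(C)C)[C@H](CCC3=C(C)CC[C@@H]4C(C)(C)CCC[C@]34C)/C(=N/N(C)C)[C@@H]2C[C@H]1C2(C)C
F6 | step 10 | (4S)-5-methyl-4-(prop-1-en-2-yl)cyclohexa-1,5-dien-1-yl acetate | CC(=O)OC1=CC[C@@H](C(C)=C)C(C)=C1
F7 | step 10 | (4S)-3-methyl-4-(prop-1-en-2-yl)cyclohex-2-en-1-one | O=C1CC[C@@H](C(C)=C)C(C)=C1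
F8 | step 10 | tert-butyldimethyl{3-[(1S,6S)-1-methyl-6-(prop-1-en-2-yl)-3-(trimethylsilyloxy)cyclohex-2-en-1-yl]propoxy}silane | C[Si](C)(C)OC1=C[C@@](C)(CCCO[Si](C)(C)C(C)(C)C)[C@H](C(C)=C)CC1
F9 | step 10 | (2R,3S,4S)-3-[3-(tert-butyldimethylsilyloxy)propyl]-3-methyl-4-(prop-1-en-2-yl)-2-{2-[(4aR,8aS)-2,5,5,8a-tetramethyl-3,4,4a,5,6,7,8,8a-octahydronaphthalen-1-yl]ethyl}cyclohexan-1-one | O=C1CC[C@@H](C(C)=C)[C@](C)(CCCO[Si](C)(C)C(C)(C)C)[C@H]1CCC3=C(C)CC[C@@H]4C(C)(C)CCC[C@]34C
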